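The earlier runs and the new flask come from a simulation for substances that don't exist, and the scatter is random.

Late in both earlier runs, long after E has stopped climbing from L fed to the catalyst J, the readings of E lie flat at about 9.10% of the L charged. So I start at that end and work back to the peak of the new flask.

| setting | north-west | east | flask |
|---|---|---|---|
| L | 0.13 M (fed, over 10 min) | 0.30 M (fed, over 10 min) | 0.20 M (fed, over 10 min) |
| J | 4 mM | 4 mM | 4.0 mM |
| remark | run made earlier; the fed solution adds 0.20 times the starting volume | run made earlier; the fed solution adds 0.20 times the starting volume | the fed solution adds 0.20 times the starting volume |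
| time |  |  | 10 h |

| run | time / h | E / % |
|---|---|---|
| north-west | 0.167 | 37.8 |
| north-west | 0.333 | 79.8 |
| north-west | 0.667 | 76.3 |
| north-west | 1.00 | 54.0 |
| north-west | 2.00 | 22.8 |
| north-west | 4.00 | 10.8 |
| north-west | 8.00 | 9.2 |
| east | 0.167 | 17.6 |
| east | 0.333 | 36.2 |
| east | 0.667 | 72.6 |
| east | 1.00 | 92.1 |
| east | 2.00 | 36.0 |
| east | 4.00 | 11.3 |
| east | 8.00 | 9.0 |

(standard deviation of a reading: 0.5 percentage points)

- time up to 10 h at which E stands highest
- the amount of E, in percent of the L charged, at that time

- amounts are per litre of the starting volume; all of the dose is in the solution fed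

Measured above that floor, north-west E falls between 1.00 h and 2.00 h at a first-order 1.19 h⁻¹.

The early end is a straight line. The fraction of the charge in E climbs by 2.53 h⁻¹ in north-west and 1.10 h⁻¹ in east. Scaled by L charged over J charged, these give 82.2 h⁻¹ and 82.5 h⁻¹. I carry their mean, the turnover frequency w, L turned to E per J charged per hour: 82.4 h⁻¹.

The flask has J at 2.00% of L, so its line reaches the full charge at 0.607 h.

Do the two ends meet in north-west? Run back from 1.00 h to north-west's own run-out at 0.395 h, the falling curve gives 101%, about the full charge.

The weak link is the sharp corner. The two lines start late by a mean 0.0123 h; taking a tail that long at the falling rate, I commit to 0.619 h and 98.7%.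

The forecast says 0.64 h (0.58 h to 0.71 h) and 92% (87% to 96%): “Peak height is trimmed by the tail”. My height stands above its range.

The flask peaks at 97.5% at 0.628 h, above the forecast's range. L is then down to 0.0575% of its charge. The run-out time from w, 0.607 h, comes 1.26 min before that peak.

    L + J → Z (k = 31.0 M⁻¹ s⁻¹)
    Z → G (k = 0.0290 s⁻¹)
    G → J + E (k = 0.110 s⁻¹)
    E + J ⇌ X + J, rate k4*[J]*[E] forward; the back reaction follows from the equilibrium constant (K = 10.0, k = 0.0850 M⁻¹ s⁻¹)

In a second flask, like this one but with 0.016 M of J, J is 8.00% of L, and w gives a run-out at 0.152 h, shorter than the 0.17 h feed, so the reckoned time falls inside the feed. That second flask peaks at 91.9%, lower than the first.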